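**Retrosynthetic overview**
1. Target ⇒ Δ1(2) dimer: the C1–O bond is made last by radical autoxidation (C3–H abstraction, O2 capture at C1).
2. Δ1(2) dimer ⇒ two molecules of 8-epi-xanthatin: SmI2-catalysed radical relay makes C5–C13′ (Giese addition) and then C3–C11′ (6-exo closure), so the central cyclohexene and the spiro centre are formed last.
3. 8-epi-Xanthatin ⇒ enyne lactone + methyl vinyl ketone (domino enyne ring-closing/cross metathesis builds the cycloheptene).
4. Enyne lactone ⇒ (S)-β-alkynyl aldehyde + 2-(methoxycarbonyl)allylboronate (asymmetric allylboration/lactonisation builds the cis-lactone first).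
5. Aldehyde ⇒ crotonaldehyde + TIPS-acetylene; boronate ⇒ methyl propiolate + allylcopper + formaldehyde. Ring order: lactone → cycloheptene → cyclohexene.

Assumption: xanthanolide numbering is used for the dimers; unit A is the half that carries the hydroxyl (C1–C15) and unit B the spiro-lactone half (primed numbers).

**Step 1**
Reactants: 1 (E)-but-2-enal; 2 ethynyl(triisopropyl)silane
Product: 3 (S)-3-methyl-5-(triisopropylsilyl)pent-4-ynal
Conditions: [Rh(OAc)(C2H4)2]2 (2.5 mol%), (R)-DTBM-SEGPHOS (6 mol%), MeOH, 40 °C
Reagents that add atoms: none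
Why: Rh-catalysed asymmetric conjugate alkynylation of an enal, in which the bulky silyl group and ligand suppress alkyne dimerisation and the chiral alkynylrhodium species adds to one enantioface to set C10 as S (the ligand antipode is used if the sense of induction proves opposite).

**Step 2**
Reactants: 4 methyl prop-2-ynoate; 5 allylmagnesium bromide; 6 formaldehyde
Product: 9 methyl (E)-2-(acetoxymethyl)hexa-2,5-dienoate, via vinylcopper adduct 7 (not isolated), via allylic alkoxide 8 (not isolated)
Conditions: 5, CuBr·SMe2 (1.05 equiv), THF, −78 °C; add 4; then 6 (THF solution from cracked paraformaldehyde), −78 to −20 °C; then Ac2O, 4-(dimethylamino)pyridine (cat.), 0 °C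
Reagents that add atoms: acetic anhydride, CC(=O)OC(C)=O
Why: syn-carbocupration of the ynoate by allylcopper, aldol-type hydroxymethylation of the α-cuprio acrylate and in situ O-acetylation (tandem conjugate addition–aldol); no stereocentre is formed and the alkene geometry does not matter because step 3 passes through a π-allyl intermediate.

**Step 3**
Reactants: 9 methyl (E)-2-(acetoxymethyl)hexa-2,5-dienoate
Product: 10 methyl (E)-2-[(4,4,5,5-tetramethyl-1,3,2-dioxaborolan-2-yl)methyl]hexa-2,5-dienoate
Conditions: B2pin2 (1.1 equiv), Pd2(dba)3 (2.5 mol%), DMSO, 50 °C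
Reagents that add atoms: bis(pinacolato)diboron, CC1(C)OB(OC1(C)C)B1OC(C)(C)C(C)(C)O1
Why: Miyaura-type borylation of an allylic acetate through a π-allylpalladium species places boron on the unsubstituted terminus and gives the thermodynamically preferred geometry (allyl chain cis to CH2B, trans to the ester) needed for a syn-selective allylboration.

**Step 4**
Reactants: 3 (S)-3-methyl-5-(triisopropylsilyl)pent-4-ynal; 10 methyl (E)-2-[(4,4,5,5-tetramethyl-1,3,2-dioxaborolan-2-yl)methyl]hexa-2,5-dienoate
Product: 12 (4R,5R)-4-allyl-3-methylene-5-[(2S)-2-methyl-4-(triisopropylsilyl)but-3-yn-1-yl]dihydrofuran-2(3H)-one, via boryl ether 11 (not isolated)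
Conditions: (S)-3,3′-bis(2,4,6-triisopropylphenyl)-BINOL hydrogen phosphate [(S)-TRIP] (10 mol%), 4 Å MS, toluene, 0 °C to rt; then p-TsOH·H2O (20 mol%), rt
Reagents that add atoms: none
Why: Proposed new method: chiral-phosphoric-acid-catalysed allylboration (established for allyl and crotyl pinacol boronates) is applied to a 2-alkoxycarbonyl allylboronate (whose Brønsted-acid-promoted allylboration/lactonisation is established); the acid hydrogen-bonds to a boronate oxygen in a closed chair transition state, the chain cis to CH2B sits axial and gives the syn adduct (hence the cis C7/C8 lactone), the catalyst selects the Si face of the aldehyde (8R, therefore 7R) over the remote C10 centre, and acid then closes the lactone.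

**Step 5**
Reactants: 12 (4R,5R)-4-allyl-3-methylene-5-[(2S)-2-methyl-4-(triisopropylsilyl)but-3-yn-1-yl]dihydrofuran-2(3H)-one
Product: 13 (4R,5R)-4-allyl-3-methylene-5-[(2S)-2-methylbut-3-yn-1-yl]dihydrofuran-2(3H)-one
Conditions: Bu4NF (1.2 equiv), AcOH (1.2 equiv), THF, 0 °C to rt
Reagents that add atoms: none
Why: fluoride-induced protodesilylation of the alkynylsilane, buffered with acetic acid so that the α-methylene lactone and the three stereocentres are untouched.

**Step 6**
Reactants: 13 (4R,5R)-4-allyl-3-methylene-5-[(2S)-2-methylbut-3-yn-1-yl]dihydrofuran-2(3H)-one; 14 but-3-en-2-one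
Product: 15 8-epi-xanthatin, (3aR,7S,8aR)-7-methyl-3-methylene-6-[(E)-3-oxobut-1-enyl]-3,3a,4,7,8,8a-hexahydro-2H-cyclohepta[b]furan-2-one
Conditions: 14 (5 equiv), second-generation Hoveyda–Grubbs catalyst (15 mol%), CH2Cl2, 40 °C
Reagents that add atoms: none
Why: domino ring-closing enyne metathesis/cross-metathesis, in which the carbene formed at the allyl terminus closes the seven-membered ring onto the alkyne and the resulting vinyl carbene is captured by the enone to give the (E)-dienone; the electron-poor 1,1-disubstituted methylene lactone is inert and no stereocentre is touched.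

**Step 7**
Reactants: 15 8-epi-xanthatin (two molecules)
Product: 16 Δ1(2) dimer (3S,5S,7R,8R,10S,11′S,7′R,8′R,10′S) joined by C5–C13′ and C3–C11′ bonds
Conditions: SmI2 (20 mol%), THF (0.25 M), 45 °C, Ar, dark; air, pH 7 buffer; run to about 60% conversion and recycle 15
Reagents that add atoms: none
Why: Proposed new method: SmI2-catalysed radical-relay formal [4+2], in which divalent samarium reduces the dienone of one molecule to a samarium-bound dienyl ketyl whose δ-carbon (C5) adds Giese-fashion to the exo-methylene carbon (C13′) of a second molecule, the resulting electrophilic α-lactone radical (C11′) closes 6-exo onto C3 of the tethered electron-rich trivalent-samarium dienolate, and back electron transfer from the new unconjugated ketyl regenerates SmI2 (closest known chemistry: SmI2-catalysed radical-relay cyclisations of ketones with alkenes and reductive δ-coupling of dienones); C5 reacts on the ring face anti to H-7, H-8 and H-10, the pairing found in the natural dimers, the planar C11′ radical closes on its convex face syn to H-7′ and anti to C6′, and C3 (drawn as the major epimer) is made planar again in step 8.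

**Step 8**
Reactants: 16 Δ1(2) dimer
Product: 18 CNP0168949.1 (1S,5S,7R,8R,10S,11′S,7′R,8′R,10′S), via C1-hydroperoxide 17 (not isolated)
Conditions: O2 (1 atm), N-hydroxyphthalimide (10 mol%), Co(acac)2 (0.5 mol%), MeCN, 25 °C; then PPh3 (1.05 equiv), 0 °C
Reagents that add atoms: dioxygen, O=O
Why: radical-chain autoxidation, in which the phthalimide-N-oxyl radical abstracts the weak tertiary, allylic, α-keto C3–H, the delocalised dienoxyl radical captures triplet O2 at C1 to give the conjugated γ-hydroperoxy enone (as in Δ5-3-keto steroid autoxidation) and PPh3 reduces the O–O bond; oxygen enters axially on the cyclohexene face anti to C5–H and away from the C7′ ring, setting C1 (S) trans to H-5, which a suprafacial singlet-oxygen ene reaction could not deliver.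

**Compound list**
1 | (E)-but-2-enal | C/C=C/C=O | starting material
2 | ethynyl(triisopropyl)silane (acetylene carrying a TIPS protecting group) | C#C[Si](C(C)C)(C(C)C)C(C)C | starting material
3 | (S)-3-methyl-5-(triisopropylsilyl)pent-4-ynal | O=CC[C@H](C)C#C[Si](C(C)C)(C(C)C)C(C)C | intermediate
4 | methyl prop-2-ynoate | C#CC(=O)OC | starting material
5 | allylmagnesium bromide | C=CC[Mg]Br | starting material
6 | formaldehyde | C=O | starting material
7 | methyl (Z)-2-cuprio-hexa-2,5-dienoate (vinylcopper adduct) | C=CC/C=C(\[Cu])C(=O)OC | intermediate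
8 | methyl (E)-2-(hydroxymethyl)hexa-2,5-dienoate (present as its metal alkoxide) | C=CC/C=C(\CO)C(=O)OC | intermediate
9 | methyl (E)-2-(acetoxymethyl)hexa-2,5-dienoate | C=CC/C=C(\COC(C)=O)C(=O)OC | intermediate
10 | methyl (E)-2-[(4,4,5,5-tetramethyl-1,3,2-dioxaborolan-2-yl)methyl]hexa-2,5-dienoate | C=CC/C=C(\CB1OC(C)(C)C(C)(C)O1)C(=O)OC | intermediate
11 | methyl (3R,4R,6S)-3-allyl-6-methyl-2-methylene-4-[(pinacolatoboryl)oxy]-8-(triisopropylsilyl)oct-7-ynoate | C=C(C(=O)OC)[C@@H](CC=C)[C@H](OB1OC(C)(C)C(C)(C)O1)C[C@H](C)C#C[Si](C(C)C)(C(C)C)C(C)C | intermediate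
12 | (4R,5R)-4-allyl-3-methylene-5-[(2S)-2-methyl-4-(triisopropylsilyl)but-3-yn-1-yl]dihydrofuran-2(3H)-one | C=C1C(=O)O[C@H](C[C@H](C)C#C[Si](C(C)C)(C(C)C)C(C)C)[C@@H]1CC=C | intermediate
13 | (4R,5R)-4-allyl-3-methylene-5-[(2S)-2-methylbut-3-yn-1-yl]dihydrofuran-2(3H)-one | C=C1C(=O)O[C@H](C[C@H](C)C#C)[C@@H]1CC=C | intermediate
14 | but-3-en-2-one (methyl vinyl ketone) | C=CC(C)=O | starting material
15 | 8-epi-xanthatin | C=C1C(=O)O[C@@H]2C[C@H](C)C(/C=C/C(C)=O)=CC[C@H]12 | intermediate
16 | Δ1(2) dimer (3S,5S,7R,8R,10S,11′S,7′R,8′R,10′S): unit A has the C1=C2 alkene and 3-H/3-acetyl, C5–C13′ and C3–C11′ bonds, spiro centre C11′; unit B keeps its dienone | C=C1C(=O)O[C@@H]2C[C@H](C)C3=C[C@H](C(C)=O)[C@@]4(C[C@@H]3C[C@H]12)C(=O)O[C@@H]1C[C@H](C)C(/C=C/C(C)=O)=CC[C@@H]14 | intermediate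
17 | (1S)-1-hydroperoxy-Δ2(3) dimer (C1-hydroperoxide of the target skeleton) | C=C1C(=O)O[C@@H]2C[C@H](C)[C@@]3(OO)C=C(C(C)=O)[C@@]4(C[C@@H]3C[C@H]12)C(=O)O[C@@H]1C[C@H](C)C(/C=C/C(C)=O)=CC[C@@H]14 | intermediate
18 | CNP0168949.1, (1S,5S,7R,8R,10S,11′S,7′R,8′R,10′S)-1-hydroxy-Δ2(3) dimer | C=C1C(=O)O[C@@H]2C[C@H](C)[C@@]3(O)C=C(C(C)=O)[C@@]4(C[C@@H]3C[C@H]12)C(=O)O[C@@H]1C[C@H](C)C(/C=C/C(C)=O)=CC[C@@H]14 | target

**Step count**
Total: 8 steps. Longest linear sequence: 7 steps (4/5/6 → 9 → 10 → 12 → 13 → 15 → 16 → 18).

**Three steps most likely to fail**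

Step 7 (radical-relay dimerisation). The δ- versus β-coupling of the dienyl ketyl, premature reduction of the C11′ radical, the π-face used at C5 and over-reaction of 16 to trimers are all untested. The fallback gives up the radical relay for a thermal, concerted endo Diels–Alder dimerisation: it sets out from 15 (neat or 3 M in toluene, BHT, 60–80 °C, dark) and comes back to the route at 16; no new compound is made on the way (F0).

Step 4 (catalytic asymmetric allylboration). The electron-poor boronate may react too slowly, or with too little facial control, under phosphoric-acid catalysis. The fallback replaces the boronate by an allylindium Barbier reaction: it sets out from 9, which with 3, Pd(PPh3)4 (5 mol%) and InI in THF–H2O gives the open-chain hydroxy ester methyl (3R,4R,6S)-3-allyl-4-hydroxy-6-methyl-2-methylene-8-(triisopropylsilyl)oct-7-ynoate F1 as a cis-selective mixture with its (3S,4S,6S) isomer. Lactonisation with p-TsOH and chromatographic removal of the unwanted isomer bring it back to the route at 12.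

Step 8 (radical γ-oxygenation). Hydrogen abstraction may compete at the allylic C6′–H2 of unit B, and O2 may enter at C3 or on the wrong face of C1.

**Further compounds**
F0 | step 7 | none | none
F1 | step 4 | methyl (3R,4R,6S)-3-allyl-4-hydroxy-6-methyl-2-methylene-8-(triisopropylsilyl)oct-7-ynoate | C=C(C(=O)OC)[C@@H](CC=C)[C@H](O)C[C@H](C)C#C[Si](C(C)C)(C(C)C)C(C)C
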